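Slowness bought the target nothing in the spring run. At 2.00 min its side product read 70.0%, less than the 76.7% of the summer run at 0.833 min, yet spring's target ended at 19.4% against summer's 21.6%. The autumn run, with 3 mol% of free catalyst instead of 2 mol%, ended at 28.9%.

| flask | starting material | second substrate | reagent | free catalyst | temperature | remark | time |
|---|---|---|---|---|---|---|---|
| spring | 0.40 M | 0.50 equiv | 1.3 equiv | 2 mol% | −15 °C | run made earlier |  |
| summer | 0.56 M | 0.50 equiv | 1.3 equiv | 2 mol% | 0 °C | run made earlier |  |
| dusk | 0.88 M | 0.50 equiv | 1.3 equiv | 2 mol% | −15 °C | run made earlier |  |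
| autumn | 0.40 M | 0.50 equiv | 1.3 equiv | 3 mol% | 0 °C | run made earlier |  |
| amber | 0.40 M | 0.500 equiv (fed, over 1.5 min) | 1.30 equiv | 2 mol% | 0 °C | all else is in the flask from the start; the feed brings no volume worth counting | 2.0 min |
| blue | 0.40 M (fed, over 1.5 min) | 0.500 equiv | 1.30 equiv | 2 mol% |  | the addition at −40 °C, then warmed to 0 °C; the feed brings no volume worth counting | 2.0 min |
| red | 0.40 M (fed, over 1.5 min) | 0.500 equiv | 1.30 equiv | 2 mol% | 0 °C | all else is in the flask from the start; the feed brings no volume worth counting | 2.0 min |
| ochre | 0.40 M | 0.500 equiv | 1.30 equiv | 2 mol% | 0 °C | everything together at the start | 2.0 min |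
| teal | 0.40 M | 0.500 equiv | 1.30 equiv | 2 mol% |  | everything together at the start at −40 °C, warmed to 0 °C at 1.5 min | 2.0 min |

- spring (time / min: side product / %, target / %): 0.333: 13.0, 11.7; 0.833: 39.4, 16.4; 2.00: 70.0, 18.4; 3.00: 76.6, 19.4
- summer (time / min: side product / %, target / %): 0.333: 56.7, 20.8; 0.833: 76.7, 22.1; 1.50: 77.4, 21.7; 2.50: 78.1, 21.6
- dusk (time / min: side product / %, target / %): 0.667: 58.2, 16.6; 2.00: 81.6, 17.2; 3.00: 82.1, 17.6; 5.00: 83.0, 17.8
- autumn (time / min: side product / %, target / %): 0.667: 66.7, 28.8; 1.33: 71.9, 28.3; 2.00: 71.9, 28.0; 2.50: 71.1, 28.9

(scatter of a reading: 0.5 percentage points)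

- in percentages every species weighs as the starting material in it: one side product counts as two
- reactions considered so far: second substrate + free catalyst <-> catalyst intermediate B; reagent + catalyst intermediate B -> free catalyst + second product; starting material + target -> side product; starting material + free catalyst <-> catalyst intermediate A; reagent + catalyst intermediate A -> free catalyst + target

- which flask leads in amount of side product, in percent of the starting material charged ("all alike" within 1.5 percentage points) (amber / blue / red / ochre / teal / all alike)
- how much side product is there at the end, in percent of the starting material charged: amber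
- how much side product is there at the end, in percent of the starting material charged: blue
- how much side product is there at the end, in percent of the starting material charged: red
- how much side product is there at the end, in percent of the starting material charged: ochre
- how much side product is there at the end, in percent of the starting material charged: teal

Starting material binds free catalyst as catalyst intermediate A, which reagent turns into target, while second substrate takes catalyst through catalyst intermediate B to second product. Target then meets starting material and gives side product. I wrote making as k_m[starting material] (pseudo-first-order) and burning as k_b[starting material][target], so starting material stood in both and time dropped from their ratio. I defined the selectivity factor ρ = k_m/(k_b c), with c the charge: the share of the charge at which target is made as fast as it is burnt. Loading enters k_m. Integrating over the charge, with target x as a share of it, gave x = ρ(1 − exp(−(1 + x)/(2ρ))).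

Autumn, at ochre's temperature and concentration, averaged 28.5%. Starting from that value, I solved for ρ by going round: 31.8%, 32.9%, 33.2%. Taking ρ as proportional to loading, ochre's ρ was 22.1%. Rounds on x gave 20.7%, then 20.7%, so I expected 79.3% side product in ochre.

The forecast named ochre as leader, with amber 76.5%, blue 63.5%, red 75%, ochre 78% and teal 65%, holding that “final target depends almost only on the ratio”. My ochre figure stood higher than its own.

Ochre gave 78.9% and led, with amber 74.6%, blue 59.2%, red 75.2% and teal 60.5%.

    second substrate + free catalyst ⇌ catalyst intermediate B (K = 3.00 M⁻¹, k = 5.00 M⁻¹ s⁻¹, Ea = 38.0 kJ mol⁻¹, ΔH = −27.0 kJ mol⁻¹)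
    reagent + catalyst intermediate B → free catalyst + second product (k = 1.70 M⁻¹ s⁻¹, Ea = 55.0 kJ mol⁻¹)
    starting material + target → side product (k = 0.330 M⁻¹ s⁻¹, Ea = 37.0 kJ mol⁻¹)
    starting material + free catalyst ⇌ catalyst intermediate A (K = 1.60 M⁻¹, k = 9.00 M⁻¹ s⁻¹, Ea = 49.0 kJ mol⁻¹, ΔH = −66.0 kJ mol⁻¹)
    reagent + catalyst intermediate A → free catalyst + target (k = 28.0 M⁻¹ s⁻¹, Ea = 43.0 kJ mol⁻¹)
    (constants at 0 °C)

At 2.00 min ochre held 21.0% target, lower than ρ, with 0.140% starting material left. At 2.7 mol% of free catalyst, ochre's side product has moved 5 points. There ρ scales to 29.4%, and the rounds give 26.1%, then 25.9% target, so 74.1% side product, 4.8 percentage points below ochre's.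

All runs are simulated on assumed constants, noise included.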